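## The problem

Compound 15 is a 2-aryl-3-methyl-1,4-benzodioxane neolignan. Lignan numbering is used throughout beside the benzodioxin locants: the benzylic carbon C7 (C2 of the heterocycle) carries ring A (3,4,5-trimethoxyphenyl) and O7, the neighbouring C8 (C3) carries the methyl group and O8, and the two oxygens sit on adjacent carbons of ring B and so close the dioxane ring C. A synthesis has to settle three things: which oxygen goes where on ring B (O8 on the carbon next to the ring B methoxy group, O7 on the carbon meta to it), the trans (7R,8R) arrangement as one enantiomer, and the (E)-allylic alcohol para to O8. The two stereocentres are contiguous, so one can control the other: C8 can be taken from the chiral pool and can direct C7 by 1,2-induction in an acyclic carbonyl addition, and if ring C is then closed without breaking a bond at either carbon the trans relation is locked. The delicate parts are the electron-rich cinnamyl alcohol (acid-sensitive, easily oxidised, a sink for radical cations), the benzylic C7–O bonds, which ionise under acid and would scramble C7, and C8 for as long as it is alpha to a carbonyl group. The feature that opens the key step is the 3,4,5-trioxygenation of ring B: if O8 is first bound to the central carbon of a symmetric 2,6-dimethoxyphenoxy unit, both ortho carbons carry a methoxy group and are equivalent, so O7 can replace either one by ipso substitution and the regiochemical question disappears.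

## Retrosynthesis

**Side chain (15 to 11).** The allylic alcohol of 15 is taken back to the (E)-ester 14, and the C=C bond of 14 is cut between the ring B carbon substituent and a two-carbon ester unit. This leads to aldehyde 13, its alcohol 12 and the pivalate 11. Carrying the propenyl chain through the ring closure is rejected: a styrene conjugated with ring B would be the most easily oxidised site and its radical cation takes up nucleophiles at the olefin. An aldehyde or ester on ring B would raise the oxidation potential of exactly the ring that has to be oxidised. A saturated acyloxymethyl carbon is electronically almost silent, and the pivalate also has to pass an aminolysis, a Grignard addition and a hydride reduction earlier. The forward steps are routine: ester cleavage, benzylic oxidation with in situ E-selective olefination, and 1,2-reduction.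

**Ring C (11 to 10), the key cut.** Ring C of 11 is opened at the O7–aryl bond. This gives the acyclic (1R,2R) alcohol 10, an 8-O-4′ ether whose ring B is a symmetric 2,6-dimethoxyphenoxy group; the leaving group is one methoxy group.

- Against the neighbouring cuts: cutting C7–O7 (a phenol attacking an activated benzylic carbon) needs a ring B catechol with two differentiated oxygens and exposes C7 to a benzylic cation. Cutting O8–aryl, or both aryl–oxygen bonds, needs a halogenated or aryne-type ring B and a regiochemical decision.
- What the chosen cut gains: both sp3 centres are spectators, ring B comes from a cheap symmetric phenol, and symmetry decides the regiochemistry.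
- What the forward reaction must do: a secondary alcohol has to substitute an unactivated aryl methyl ether. Ordinary nucleophilic aromatic substitution cannot do this on an electron-rich ring. The ring is therefore activated by one-electron oxidation under acridinium photocatalysis; the ring B radical cation is attacked ipso at a methoxy carbon and the methoxy group leaves as its alcohol.
- The weak point and its answer: ring A is as oxidisable as ring B and its radical cation can fragment at C7–C8. The plan answers this from within. Ring B is kept free of conjugating or deactivating groups (hence 11, not 13, as the product), base is omitted, and the tether offers a nucleophile only to a hole on ring B.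

**C7 stereocentre (10 to 9).** Alcohol 10 is traced to ketone 9 by removing the hydride at C7. A non-chelating, bulky hydride should attack anti to the perpendicular aryloxy group and past the C8 hydrogen (Felkin–Anh), which gives the threo (1R,2R) alcohol. The neighbouring option, adding the aryl group to an α-aryloxy aldehyde, would need chelation through a weakly basic aryloxy oxygen and a configurationally labile aldehyde. The forward step must not epimerise C8 and must spare the pivalate.

**C7–aryl bond (9 to 6 and 8).** Ketone 9 is cut between C7 and ring A into Weinreb amide 6 and the aryl Grignard reagent 8, made from bromide 7. Cutting C7–C8 instead would create both stereocentres at once and give up the chiral pool. The amide stops the addition at the ketone stage and holds C8 in a chelate until work-up.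

**Functional-group changes (6 to 3).** Amide 6 comes from ethyl ester 5 by aminolysis. The pivaloyloxymethyl group of 5 comes from the formyl group of 3 through alcohol 4. None of these steps touches C8.

**C8–O8 bond (3 to 1 and 2).** Ester 3 is cut at the C8–O8 bond into syringaldehyde 1 and ethyl (S)-lactate 2. Substitution at the lactate carbon with inversion gives the (R) ether, which fixes the absolute configuration of the whole route in the first step. An α-halo ketone alkylation would give the same bond only in racemic form.

## Roads not taken

**Alternative 1:** The C7–O7 bond is made last, together with the C8–H bond. A cinchona-derived squaramide base of the required handedness would promote 6-endo-trig addition of the free phenol of methyl 3-hydroxy-5-methoxy-4-{[(Z)-3-methoxy-3-oxo-1-(3,4,5-trimethoxyphenyl)prop-1-en-2-yl]oxy}benzoate A1 to its benzylic olefin carbon, followed by protonation at C8. The product would be dimethyl (2S,3R)-8-methoxy-3-(3,4,5-trimethoxyphenyl)-2,3-dihydro-1,4-benzodioxine-2,6-dicarboxylate A2.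

- Merits: both stereocentres arise from a flat precursor by catalysis, no chiral-pool material is needed, and the trans relation is the thermodynamic outcome at the epimerisable C8.
- Weak points: the acceptor in A1 is a captodative olefin with an electron-rich β-aryl group, so it is a poor electrophile. The oxa-Michael addition is reversible, and the retro-reaction erodes the C7 configuration. Ring B of A1 needs two differentiated ortho oxygens. After closure, the C8 ester of A2 must be taken down to a methyl group (reduction, activation, hydride displacement) while the ring B ester must be told apart and grown into the propenol.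
- Comparison: this road is better in that its key step creates two stereocentres, where the chosen key step creates none. The chosen plan sets against it an absolute configuration secured before the risky step, which that step cannot alter, and a shorter endgame without deoxygenation.

**Alternative 2:** Both aryl–oxygen bonds are cut. The potassium alkoxide of (1R,2R)-2-(tert-butylperoxy)-1-(3,4,5-trimethoxyphenyl)propan-1-ol A3 would add through O7 to the aryne released by fluoride from 5-(dimethoxymethyl)-3-methoxy-2-(trimethylsilyl)phenyl trifluoromethanesulfonate A4, at the aryne carbon remote from the methoxy group. The aryl anion would then attack the C8-bound peroxide oxygen and expel the tert-butoxy group. The product would be (2R,3R)-7-(dimethoxymethyl)-5-methoxy-3-methyl-2-(3,4,5-trimethoxyphenyl)-2,3-dihydro-1,4-benzodioxine A5.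

- Merits: it is the most convergent plan, ring B arrives in one operation, the methoxy group dictates the regiochemistry, and A5 is one hydrolysis away from aldehyde 13.
- Weak points: a β-peroxy alkoxide such as that of A3 is set up for fragmentation into two carbonyl compounds, and for base-induced loss of the C8 hydrogen next to the peroxide. A configurationally defined secondary alkyl tert-butyl peroxide is hard to make. An aryl anion can attack either peroxide oxygen or simply be protonated. A4 needs a multistep preparation.
- Comparison: on paper it is as short as the chosen plan or shorter. It stacks two unproven events on a fragile intermediate, whereas the chosen plan has one unproven event on a robust substrate and builds everything else from known steps.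

**Alternative 3:** The C7–O7 and O8–aryl bonds are cut. With a carbonate base, the phenoxide of 4-fluoro-3-hydroxy-5-methoxybenzaldehyde A7 would open (2R,3S)-2-methyl-3-(3,4,5-trimethoxyphenyl)oxirane A6 at benzylic C7 with inversion. The released C8 alkoxide would displace the fluoride para to the formyl group. The product would be (2R,3R)-5-methoxy-3-methyl-2-(3,4,5-trimethoxyphenyl)-2,3-dihydro-1,4-benzodioxine-7-carbaldehyde A8, identical with aldehyde 13.

- Merits: both events are of known type, the trans ring follows stereospecifically from the cis epoxide, and A8 needs only olefination and reduction to reach 15.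
- Weak points: a phenoxide can open A6 at either carbon, and attack at C8 gives the constitutional isomer with aryl and methyl exchanged. The electron-rich aryl epoxide can ionise, which leaks into the cis ring, or rearrange to a ketone at the temperature an intermolecular opening needs. A6 is not a chiral-pool compound and would come from an asymmetric oxidation that seldom gives a single enantiomer without enrichment. The fluoride of A7 is flanked by two oxygen substituents and activated by one formyl group only. A7 is not a stock phenol.
- Comparison: this road is clearly better in step count and in novelty risk. The chosen plan sets against it unambiguous connectivity at C7 and C8 (the C8–O8 bond is made at a lactate carbon with no second site), enantiopurity from the chiral pool, and aryl regiochemistry decided by symmetry. The price is about four more steps and an untested photochemical closure.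

Key step: step 7

Remark: ethyl (S)-lactate of high enantiomeric purity is assumed, since the enantiomeric purity of 15 is fixed in step 1.

## Route

Step 1
Reactants: 1 syringaldehyde (4-hydroxy-3,5-dimethoxybenzaldehyde); 2 ethyl (S)-lactate
Product: 3 ethyl (2R)-2-(4-formyl-2,6-dimethoxyphenoxy)propanoate
Conditions: PPh3, DIAD, THF, 0 °C → rt
Reagents that add atoms: none
Why: Mitsunobu reaction; the para-formyl phenol is acidic enough to protonate the betaine, and its phenoxide displaces the oxyphosphonium group at the α-ester carbon by SN2 with inversion, which turns the (S) alcohol into the (R) ether and sets C8.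

Step 2
Reactants: 3 ethyl (2R)-2-(4-formyl-2,6-dimethoxyphenoxy)propanoate
Product: 4 ethyl (2R)-2-[4-(hydroxymethyl)-2,6-dimethoxyphenoxy]propanoate
Conditions: NaBH4, EtOH, 0 °C
Reagents that add atoms: none
Why: Chemoselective borohydride reduction; the aldehyde reacts far faster than the ester at 0 °C, ethanol excludes transesterification, and C8 is not touched.

Step 3
Reactants: 4 ethyl (2R)-2-[4-(hydroxymethyl)-2,6-dimethoxyphenoxy]propanoate
Product: 5 ethyl (2R)-2-[2,6-dimethoxy-4-(pivaloyloxymethyl)phenoxy]propanoate
Conditions: PivCl, pyridine, DMAP (cat.), CH2Cl2, 0 °C → rt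
Reagents that add atoms: pivaloyl chloride, CC(C)(C)C(=O)Cl
Why: DMAP-catalysed acylation of the only hydroxyl group; the hindered pivalate is chosen to survive the organomagnesium and hydride steps and to leave ring B electronically unperturbed.

Step 4
Reactants: 5 ethyl (2R)-2-[2,6-dimethoxy-4-(pivaloyloxymethyl)phenoxy]propanoate
Product: 6 (2R)-2-[2,6-dimethoxy-4-(pivaloyloxymethyl)phenoxy]-N-methoxy-N-methylpropanamide
Conditions: MeNH(OMe)·HCl, i-PrMgCl, THF, −20 °C
Reagents that add atoms: N,O-dimethylhydroxylamine hydrochloride, CNOC.Cl
Why: Weinreb amide formation by aminolysis with the chloromagnesium amide; the activated α-aryloxy ethyl ester reacts at −20 °C, where the hindered pivalate is inert and C8 is not deprotonated.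

Step 5
Reactants: 6 (2R)-2-[2,6-dimethoxy-4-(pivaloyloxymethyl)phenoxy]-N-methoxy-N-methylpropanamide; 7 5-bromo-1,2,3-trimethoxybenzene
Product: 9 (2R)-2-[2,6-dimethoxy-4-(pivaloyloxymethyl)phenoxy]-1-(3,4,5-trimethoxyphenyl)propan-1-one, via 3,4,5-trimethoxyphenylmagnesium bromide 8 (not isolated)
Conditions: 7, Mg, THF, rt → 40 °C; then 6, THF, −10 → 0 °C; aq. NH4Cl
Reagents that add atoms: none
Why: Weinreb ketone synthesis with an aryl Grignard reagent; the magnesium chelate of the tetrahedral adduct stops the addition at the ketone stage and protects C8 from enolisation until work-up, and the pivalate is much less electrophilic than the α-aryloxy amide.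

Step 6
Reactants: 9 (2R)-2-[2,6-dimethoxy-4-(pivaloyloxymethyl)phenoxy]-1-(3,4,5-trimethoxyphenyl)propan-1-one
Product: 10 (1R,2R)-2-[2,6-dimethoxy-4-(pivaloyloxymethyl)phenoxy]-1-(3,4,5-trimethoxyphenyl)propan-1-ol
Conditions: LiBH(s-Bu)3, THF, −78 °C; aq. NH4Cl
Reagents that add atoms: none
Why: Felkin–Anh-controlled ketone reduction; the bulky, poorly chelating hydride should attack anti to the perpendicular aryloxy group and past the C8 hydrogen, so the C8 centre sets C7 as (R) by 1,2-induction (threo alcohol); the pivalate is not reduced at −78 °C.

Step 7
Reactants: 10 (1R,2R)-2-[2,6-dimethoxy-4-(pivaloyloxymethyl)phenoxy]-1-(3,4,5-trimethoxyphenyl)propan-1-ol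
Product: 11 [(2R,3R)-5-methoxy-3-methyl-2-(3,4,5-trimethoxyphenyl)-2,3-dihydro-1,4-benzodioxin-7-yl]methyl pivalate
Conditions: 9-mesityl-3,6-di-tert-butyl-10-phenylacridinium tetrafluoroborate (5 mol %), 1,2-dichloroethane/2,2,2-trifluoroethanol 4:1, 0.02 M, 455 nm LEDs, N2, 25 °C
Reagents that add atoms: none
Why: Proposed new method: the excited acridinium, a far stronger oxidant than a trialkoxybenzene requires, should take one electron from ring B of 10; since O8 is twisted out of the ring plane by its two ortho methoxy neighbours, the hole sits in the orbital with a node through the O8 carbon and large coefficients on the two methoxy-bearing carbons, and the tethered C7 hydroxyl adds ipso to one of them. Proton loss from the oxonium, protonation of the geminal methoxy group and expulsion of methanol give the radical cation of 11, which is reduced by the acridine radical (or by a further molecule of 10), so the step is redox-neutral and proton-neutral and needs no additive. The closest known reaction type is the acridinium-photocatalysed cation-radical-accelerated nucleophilic aromatic substitution of methoxyarenes by azoles, amines and other heteroatom nucleophiles; an intramolecular version in which a secondary alcohol closes a 1,4-dioxane has not been shown. Ring C closes in a six-membered mode, 6-exo-trig with respect to the ring B π bond that is attacked; the alternative five-membered spiro attack at the O8 carbon, which would start a Smiles shift, meets the orbital node. No stereocentre is formed and no bond at C7 or C8 is broken, so the (1R,2R) alcohol can only give the (2R,3R) trans ring. The selectivity needed is between the two arenes, because ring A is oxidised as easily as ring B; it is secured by the tether, which lets the hydroxyl reach only the two equivalent methoxy carbons ortho to O8, while a hole on ring A has no nucleophile within reach and returns its electron. Base is left out and the solution is kept dilute so that C7–C8 fragmentation or C7–H loss from the ring A radical cation and intermolecular substitution stay slow; the pivaloyloxymethyl group neither conjugates with ring B nor offers a labile function.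

Step 8
Reactants: 11 [(2R,3R)-5-methoxy-3-methyl-2-(3,4,5-trimethoxyphenyl)-2,3-dihydro-1,4-benzodioxin-7-yl]methyl pivalate
Product: 12 [(2R,3R)-5-methoxy-3-methyl-2-(3,4,5-trimethoxyphenyl)-2,3-dihydro-1,4-benzodioxin-7-yl]methanol
Conditions: NaOMe (cat.), MeOH, 40 °C
Reagents that add atoms: none
Why: Base-catalysed transesterification (methanolysis) of the pivalate; the molecule holds no other base-labile group, and C7 and C8 are ether carbons without acidic hydrogens.

Step 9
Reactants: 12 [(2R,3R)-5-methoxy-3-methyl-2-(3,4,5-trimethoxyphenyl)-2,3-dihydro-1,4-benzodioxin-7-yl]methanol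
Product: 14 ethyl (E)-3-[(2R,3R)-5-methoxy-3-methyl-2-(3,4,5-trimethoxyphenyl)-2,3-dihydro-1,4-benzodioxin-7-yl]prop-2-enoate, via benzodioxine-7-carbaldehyde 13 (not isolated)
Conditions: MnO2 (activated), Ph3P=CHCO2Et, CH2Cl2, rt → 40 °C
Reagents that add atoms: ethyl (triphenylphosphoranylidene)acetate, CCOC(=O)C=P(c1ccccc1)(c1ccccc1)c1ccccc1
Why: Tandem benzylic oxidation and Wittig olefination; MnO2 oxidises only the benzylic alcohol, and the stabilised ylide traps the electron-rich aldehyde as it forms and gives the (E)-ester under the usual thermodynamic control of stabilised ylides.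

Step 10
Reactants: 14 ethyl (E)-3-[(2R,3R)-5-methoxy-3-methyl-2-(3,4,5-trimethoxyphenyl)-2,3-dihydro-1,4-benzodioxin-7-yl]prop-2-enoate
Product: 15 (E)-3-[(2R,3R)-5-methoxy-3-methyl-2-(3,4,5-trimethoxyphenyl)-2,3-dihydro-1,4-benzodioxin-7-yl]prop-2-en-1-ol
Conditions: i-Bu2AlH, CH2Cl2, −78 °C; aq. potassium sodium tartrate
Reagents that add atoms: none
Why: 1,2-reduction of the α,β-unsaturated ester by the aluminium hydride at low temperature; the olefin geometry is kept, and the neutral tartrate work-up spares the acid-sensitive cinnamyl alcohol.

## Compound list

1 | syringaldehyde (4-hydroxy-3,5-dimethoxybenzaldehyde) | COc1cc(C=O)cc(OC)c1O | starting material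
2 | ethyl (S)-lactate | CCOC(=O)[C@H](C)O | starting material
3 | ethyl (2R)-2-(4-formyl-2,6-dimethoxyphenoxy)propanoate | CCOC(=O)[C@@H](C)Oc1c(OC)cc(C=O)cc1OC | intermediate
4 | ethyl (2R)-2-[4-(hydroxymethyl)-2,6-dimethoxyphenoxy]propanoate | CCOC(=O)[C@@H](C)Oc1c(OC)cc(CO)cc1OC | intermediate
5 | ethyl (2R)-2-[2,6-dimethoxy-4-(pivaloyloxymethyl)phenoxy]propanoate | CCOC(=O)[C@@H](C)Oc1c(OC)cc(COC(=O)C(C)(C)C)cc1OC | intermediate
6 | (2R)-2-[2,6-dimethoxy-4-(pivaloyloxymethyl)phenoxy]-N-methoxy-N-methylpropanamide | CON(C)C(=O)[C@@H](C)Oc1c(OC)cc(COC(=O)C(C)(C)C)cc1OC | intermediate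
7 | 5-bromo-1,2,3-trimethoxybenzene | COc1cc(Br)cc(OC)c1OC | starting material
8 | 3,4,5-trimethoxyphenylmagnesium bromide | COc1cc([Mg]Br)cc(OC)c1OC | intermediate (not isolated)
9 | (2R)-2-[2,6-dimethoxy-4-(pivaloyloxymethyl)phenoxy]-1-(3,4,5-trimethoxyphenyl)propan-1-one | COc1cc(C(=O)[C@@H](C)Oc2c(OC)cc(COC(=O)C(C)(C)C)cc2OC)cc(OC)c1OC | intermediate
10 | (1R,2R)-2-[2,6-dimethoxy-4-(pivaloyloxymethyl)phenoxy]-1-(3,4,5-trimethoxyphenyl)propan-1-ol | COc1cc([C@@H](O)[C@@H](C)Oc2c(OC)cc(COC(=O)C(C)(C)C)cc2OC)cc(OC)c1OC | intermediate
11 | [(2R,3R)-5-methoxy-3-methyl-2-(3,4,5-trimethoxyphenyl)-2,3-dihydro-1,4-benzodioxin-7-yl]methyl pivalate | COc1cc([C@H]2Oc3cc(COC(=O)C(C)(C)C)cc(OC)c3O[C@@H]2C)cc(OC)c1OC | intermediate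
12 | [(2R,3R)-5-methoxy-3-methyl-2-(3,4,5-trimethoxyphenyl)-2,3-dihydro-1,4-benzodioxin-7-yl]methanol | COc1cc([C@H]2Oc3cc(CO)cc(OC)c3O[C@@H]2C)cc(OC)c1OC | intermediate
13 | (2R,3R)-5-methoxy-3-methyl-2-(3,4,5-trimethoxyphenyl)-2,3-dihydro-1,4-benzodioxine-7-carbaldehyde | COc1cc([C@H]2Oc3cc(C=O)cc(OC)c3O[C@@H]2C)cc(OC)c1OC | intermediate (not isolated)
14 | ethyl (E)-3-[(2R,3R)-5-methoxy-3-methyl-2-(3,4,5-trimethoxyphenyl)-2,3-dihydro-1,4-benzodioxin-7-yl]prop-2-enoate | COc1cc([C@H]2Oc3cc(/C=C/C(=O)OCC)cc(OC)c3O[C@@H]2C)cc(OC)c1OC | intermediate
15 | (E)-3-[(2R,3R)-5-methoxy-3-methyl-2-(3,4,5-trimethoxyphenyl)-2,3-dihydro-1,4-benzodioxin-7-yl]prop-2-en-1-ol | COc1cc([C@H]2Oc3cc(/C=C/CO)cc(OC)c3O[C@@H]2C)cc(OC)c1OC | target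

## Step count and least certain steps

Total step count: 10. Longest linear sequence: 10 steps (from 1 and 2 to 15); reagent 8 is made in the flask within step 5.

**Step 7 (bears the label "Proposed new method:").**
- What may go wrong: the hole is spent without ring closure. Ring A is oxidised in competition and its radical cation fragments at C7–C8 or loses the C7 hydrogen. Addition of a hindered secondary alcohol to the ring B radical cation may be reversible and too slow against back electron transfer. An ipso attack at the O8 carbon would start a Smiles-type aryl shift and lead to the regioisomeric ring.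
- Fallback (known chemistry, same O7–aryl bond, made by palladium-catalysed intramolecular etherification of an aryl bromide): it sets out from ethyl (S)-lactate 2 and returns to the route at pivalate 11, in the same number of steps.
  - 3-Bromo-4-hydroxy-5-methoxybenzaldehyde F1 takes the place of 1. Mitsunobu coupling with 2 gives ethyl (2R)-2-(2-bromo-4-formyl-6-methoxyphenoxy)propanoate F2.
  - NaBH4 in ethanol gives ethyl (2R)-2-[2-bromo-4-(hydroxymethyl)-6-methoxyphenoxy]propanoate F3, and pivaloylation gives ethyl (2R)-2-[2-bromo-6-methoxy-4-(pivaloyloxymethyl)phenoxy]propanoate F4.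
  - Aminolysis as in step 4 gives (2R)-2-[2-bromo-6-methoxy-4-(pivaloyloxymethyl)phenoxy]-N-methoxy-N-methylpropanamide F5. Addition of Grignard reagent 8 gives (2R)-2-[2-bromo-6-methoxy-4-(pivaloyloxymethyl)phenoxy]-1-(3,4,5-trimethoxyphenyl)propan-1-one F6.
  - Reduction with LiBH(s-Bu)3 gives (1R,2R)-2-[2-bromo-6-methoxy-4-(pivaloyloxymethyl)phenoxy]-1-(3,4,5-trimethoxyphenyl)propan-1-ol F7.
  - Pd(OAc)2, 2-(di-tert-butylphosphino)-1,1′-binaphthyl and Cs2CO3 in toluene at 70 °C then join O7 to the brominated carbon and give 11, again without touching C7 or C8.

**Step 6.**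
- What may go wrong: poor facial selectivity. Lithium may be held between the carbonyl oxygen, O8 and an ortho methoxy group of ring B, which turns hydride delivery toward the erythro alcohol.
- Fallback (use chelation on purpose, then invert C7): it sets out from ketone 9 and returns at alcohol 10.
  - Zn(BH4)2 in Et2O at 0 °C should give (1S,2R)-2-[2,6-dimethoxy-4-(pivaloyloxymethyl)phenoxy]-1-(3,4,5-trimethoxyphenyl)propan-1-ol F8 by chelation control.
  - Mitsunobu reaction with 4-nitrobenzoic acid (PPh3, DIAD, THF) inverts C7 to (1R,2R)-2-[2,6-dimethoxy-4-(pivaloyloxymethyl)phenoxy]-1-(3,4,5-trimethoxyphenyl)propyl 4-nitrobenzoate F9.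
  - K2CO3 in MeOH at 0 °C cleaves the activated aryl ester much faster than the pivalate and gives 10.

**Step 1.**
- What may go wrong: slow, incomplete coupling, because the phenoxide is flanked by two methoxy groups and weakened by the formyl group. Side reactions would be elimination of the activated lactate or partial loss of configuration.
- Fallback (separate activation and displacement): it sets out from 2 and returns at 3. Tf2O and 2,6-lutidine in CH2Cl2 at −78 °C give ethyl (2S)-2-(trifluoromethylsulfonyloxy)propanoate F10. The potassium phenoxide of 1 (K2CO3, MeCN, 0 °C → rt) displaces the triflate with inversion.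

**Step 5.**
- What may go wrong: attack of the aryl Grignard reagent on the pivalate carbonyl, which removes the protecting group and consumes reagent, and enolisation toward C8 once the ketone is released.
- Fallback (keep the ester protecting group out of the organomagnesium steps): it sets out from alcohol 4 and returns at ketone 9.
  - Aminolysis of 4 with one more equivalent of i-PrMgCl gives (2R)-2-[4-(hydroxymethyl)-2,6-dimethoxyphenoxy]-N-methoxy-N-methylpropanamide F11.
  - Its magnesium alkoxide is treated with an excess of 8 and gives (2R)-2-[4-(hydroxymethyl)-2,6-dimethoxyphenoxy]-1-(3,4,5-trimethoxyphenyl)propan-1-one F12.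
  - Pivaloylation under the conditions of step 3 gives 9.

## Further compounds

F1 | step 7 | 3-bromo-4-hydroxy-5-methoxybenzaldehyde | COc1cc(C=O)cc(Br)c1O
F2 | step 7 | ethyl (2R)-2-(2-bromo-4-formyl-6-methoxyphenoxy)propanoate | CCOC(=O)[C@@H](C)Oc1c(Br)cc(C=O)cc1OC
F3 | step 7 | ethyl (2R)-2-[2-bromo-4-(hydroxymethyl)-6-methoxyphenoxy]propanoate | CCOC(=O)[C@@H](C)Oc1c(Br)cc(CO)cc1OC
F4 | step 7 | ethyl (2R)-2-[2-bromo-6-methoxy-4-(pivaloyloxymethyl)phenoxy]propanoate | CCOC(=O)[C@@H](C)Oc1c(Br)cc(COC(=O)C(C)(C)C)cc1OC
F5 | step 7 | (2R)-2-[2-bromo-6-methoxy-4-(pivaloyloxymethyl)phenoxy]-N-methoxy-N-methylpropanamide | CON(C)C(=O)[C@@H](C)Oc1c(Br)cc(COC(=O)C(C)(C)C)cc1OC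
F6 | step 7 | (2R)-2-[2-bromo-6-methoxy-4-(pivaloyloxymethyl)phenoxy]-1-(3,4,5-trimethoxyphenyl)propan-1-one | COc1cc(C(=O)[C@@H](C)Oc2c(Br)cc(COC(=O)C(C)(C)C)cc2OC)cc(OC)c1OC
F7 | step 7 | (1R,2R)-2-[2-bromo-6-methoxy-4-(pivaloyloxymethyl)phenoxy]-1-(3,4,5-trimethoxyphenyl)propan-1-ol | COc1cc([C@@H](O)[C@@H](C)Oc2c(Br)cc(COC(=O)C(C)(C)C)cc2OC)cc(OC)c1OC
F8 | step 6 | (1S,2R)-2-[2,6-dimethoxy-4-(pivaloyloxymethyl)phenoxy]-1-(3,4,5-trimethoxyphenyl)propan-1-ol | COc1cc([C@H](O)[C@@H](C)Oc2c(OC)cc(COC(=O)C(C)(C)C)cc2OC)cc(OC)c1OC
F9 | step 6 | (1R,2R)-2-[2,6-dimethoxy-4-(pivaloyloxymethyl)phenoxy]-1-(3,4,5-trimethoxyphenyl)propyl 4-nitrobenzoate | COc1cc([C@@H](OC(=O)c3ccc(cc3)[N+](=O)[O-])[C@@H](C)Oc2c(OC)cc(COC(=O)C(C)(C)C)cc2OC)cc(OC)c1OC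
F10 | step 1 | ethyl (2S)-2-(trifluoromethylsulfonyloxy)propanoate | CCOC(=O)[C@H](C)OS(=O)(=O)C(F)(F)F
F11 | step 5 | (2R)-2-[4-(hydroxymethyl)-2,6-dimethoxyphenoxy]-N-methoxy-N-methylpropanamide | CON(C)C(=O)[C@@H](C)Oc1c(OC)cc(CO)cc1OC
F12 | step 5 | (2R)-2-[4-(hydroxymethyl)-2,6-dimethoxyphenoxy]-1-(3,4,5-trimethoxyphenyl)propan-1-one | COc1cc(C(=O)[C@@H](C)Oc2c(OC)cc(CO)cc2OC)cc(OC)c1OC
A1 | alternative 1 | methyl 3-hydroxy-5-methoxy-4-{[(Z)-3-methoxy-3-oxo-1-(3,4,5-trimethoxyphenyl)prop-1-en-2-yl]oxy}benzoate | COC(=O)/C(Oc1c(O)cc(C(=O)OC)cc1OC)=C/c1cc(OC)c(OC)c(OC)c1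
A2 | alternative 1 | dimethyl (2S,3R)-8-methoxy-3-(3,4,5-trimethoxyphenyl)-2,3-dihydro-1,4-benzodioxine-2,6-dicarboxylate | COc1cc([C@H]2Oc3cc(C(=O)OC)cc(OC)c3O[C@@H]2C(=O)OC)cc(OC)c1OC
A3 | alternative 2 | (1R,2R)-2-(tert-butylperoxy)-1-(3,4,5-trimethoxyphenyl)propan-1-ol | COc1cc([C@@H](O)[C@@H](C)OOC(C)(C)C)cc(OC)c1OC
A4 | alternative 2 | 5-(dimethoxymethyl)-3-methoxy-2-(trimethylsilyl)phenyl trifluoromethanesulfonate | COC(OC)c1cc(OC)c([Si](C)(C)C)c(OS(=O)(=O)C(F)(F)F)c1
A5 | alternative 2 | (2R,3R)-7-(dimethoxymethyl)-5-methoxy-3-methyl-2-(3,4,5-trimethoxyphenyl)-2,3-dihydro-1,4-benzodioxine | COc1cc([C@H]2Oc3cc(C(OC)OC)cc(OC)c3O[C@@H]2C)cc(OC)c1OC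
A6 | alternative 3 | (2R,3S)-2-methyl-3-(3,4,5-trimethoxyphenyl)oxirane | COc1cc([C@@H]2O[C@@H]2C)cc(OC)c1OC
A7 | alternative 3 | 4-fluoro-3-hydroxy-5-methoxybenzaldehyde | COc1cc(C=O)cc(O)c1F
A8 | alternative 3 | (2R,3R)-5-methoxy-3-methyl-2-(3,4,5-trimethoxyphenyl)-2,3-dihydro-1,4-benzodioxine-7-carbaldehyde | COc1cc([C@H]2Oc3cc(C=O)cc(OC)c3O[C@@H]2C)cc(OC)c1OC
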